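**Retrosynthetic overview**

1. The target is numbered as a heptanedioate (C1 ester carbonyl, C2 the CH carrying 4-methylpent-3-enyl, C3–C5 methylenes, C6 the CH carrying 3-(furan-3-yl)propyl, C7 acid carbonyl). It is cut at C2–C3 into a racemic C9 α-bromo anilide (C1, C2 and the side chain) and a C12 (R)-α-allyl N-acyl oxazolidinone (C3–C7 and the furylpropyl chain).
2. The union is a nickel-hydride enantioconvergent hydroalkylation: the terminal olefin (C3=C4) is hydrometalated in the flask and both enantiomers of the bromide are funnelled to (R)-C2.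
3. Enabling feature: C2 is a tertiary CH between the C1 carbonyl (so a C2 radical is stabilised and the C2–Br configuration is erased) and the unbranched C3H2–C4H2–C5H2 tether (so C3 can be the terminus of a monosubstituted olefin). The only other C=C is trisubstituted and reachable from the C2 radical only by 4-exo or 5-endo closure, and the furan ring is inert to Ni–H.
4. C6 is set beforehand by auxiliary-controlled allylation; C2 and C6 are 1,5-related and cannot bias each other, so the ligand alone fixes (2R,6S). The termini are told apart by their masks: the C1 anilide becomes the methyl ester through its O-methyl imidate salt, and the C7 imide becomes the acid last.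
5. No ring is formed: the furan ring is bought as 3-bromofuran and attached by B-alkyl Suzuki coupling; the oxazolidinone ring is temporary and leaves in the last step.

Key step: step 7

Remark: the sense of induction of the nickel/bis(oxazoline) catalyst in step 7 is assumed to be selectable by the ligand antipode; which antipode gives (R) at C2 is to be fixed on a model olefin before 19 is committed.

**Route**

Step 1
Reactants: 1 (4-carboxybutyl)triphenylphosphonium bromide; 2 acetone
Product: 4 6-methylhept-5-enoic acid, via phosphonium ylide 3 (not isolated)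
Conditions: KOtBu (2.2 equiv), THF, 0 °C to rt; then 2, 0 °C to rt; aq. HCl work-up
Reagents that add atoms: none
Why: Wittig olefination of the symmetrical ketone with the non-stabilised ylide (the first equivalent of base is consumed by the acid) should give the trisubstituted olefin with no E/Z issue.

Step 2
Reactants: 4 6-methylhept-5-enoic acid; 5 N-benzylaniline
Product: 7 N-benzyl-6-methyl-N-phenylhept-5-enamide, via acid chloride 6 (not isolated)
Conditions: (COCl)2, DMF (cat.), CH2Cl2, 0 °C to rt; evaporate; then 5, pyridine, DMAP (cat.), CH2Cl2, 0 °C to rt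
Reagents that add atoms: none
Why: The weakly nucleophilic secondary aniline needs the acid chloride, which oxalyl chloride/catalytic DMF should form at 0 °C without touching the trisubstituted olefin, pyridine taking up the HCl (amide formation from an acid chloride).

Step 3
Reactants: 7 N-benzyl-6-methyl-N-phenylhept-5-enamide
Product: 9 rac-N-benzyl-2-bromo-6-methyl-N-phenylhept-5-enamide, via lithium enolate 8 (not isolated)
Conditions: LiN(iPr)2, THF, −78 °C; cannulate into NBS, THF, −78 °C; aq. NH4Cl
Reagents that add atoms: N-bromosuccinimide, O=C1CCC(=O)N1Br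
Why: Electrophilic α-bromination of the amide lithium enolate (inverse addition to limit proton exchange and dibromination) should be far faster than attack of Br+ on the olefin, and the new centre is deliberately left racemic because step 7 is enantioconvergent.

Step 4
Reactants: 10 (S)-4-benzyloxazolidin-2-one; 11 pent-4-enoyl chloride
Product: 13 (S)-4-benzyl-3-(pent-4-enoyl)oxazolidin-2-one, via lithiated oxazolidinone 12 (not isolated)
Conditions: n-BuLi, THF, −78 °C; then 11, −78 to 0 °C
Reagents that add atoms: none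
Why: N-acylation of the lithiated oxazolidinone with an acid chloride is the standard entry to Evans imides and leaves the terminal olefin untouched.

Step 5
Reactants: 13 (S)-4-benzyl-3-(pent-4-enoyl)oxazolidin-2-one; 14 3-bromofuran
Product: 16 (S)-4-benzyl-3-[5-(furan-3-yl)pentanoyl]oxazolidin-2-one, via B-alkyl borane 15 (not isolated)
Conditions: 9-BBN-H, THF, 0 °C to rt; then 14, PdCl2(dppf) (cat.), AsPh3 (cat.), Cs2CO3, DMF/THF/H2O, rt
Reagents that add atoms: none
Why: Anti-Markovnikov hydroboration of the monosubstituted olefin (imide carbonyls inert to 9-BBN) followed by B-alkyl Suzuki–Miyaura coupling under mild carbonate conditions should attach the furan through its C3 without cleaving the imide.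

Step 6
Reactants: 16 (S)-4-benzyl-3-[5-(furan-3-yl)pentanoyl]oxazolidin-2-one; 17 allyl iodide
Product: 19 (4S)-4-benzyl-3-[(2R)-5-(furan-3-yl)-2-(prop-2-en-1-yl)pentanoyl]-1,3-oxazolidin-2-one, via sodium Z-enolate 18 (not isolated)
Conditions: NaN(SiMe3)2, THF, −78 °C; then 17, −78 to −45 °C
Reagents that add atoms: none
Why: Evans asymmetric alkylation, in which the chelated Z-enolate is allylated by the activated electrophile on the face opposite the C4 benzyl group, should set the (R) α-centre (the later C6), and the product can be purified to a single diastereomer.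

Step 7
Reactants: 9 rac-N-benzyl-2-bromo-6-methyl-N-phenylhept-5-enamide; 19 (4S)-4-benzyl-3-[(2R)-5-(furan-3-yl)-2-(prop-2-en-1-yl)pentanoyl]-1,3-oxazolidin-2-one
Product: 20 (2R,6S)-N-benzyl-7-[(4S)-4-benzyl-2-oxo-1,3-oxazolidin-3-yl]-6-[3-(furan-3-yl)propyl]-2-(4-methylpent-3-en-1-yl)-7-oxo-N-phenylheptanamide
Conditions: NiBr2·glyme (cat.), chiral bis(oxazoline) ligand (cat., antipode chosen for (R)-C2), (EtO)3SiH, K3PO4·H2O, DMA/THF, rt; 9 in excess
Reagents that add atoms: none
Why: A nickel hydride formed from NiBr2·glyme, the ligand, the silane and phosphate should insert the monosubstituted olefin of 19 anti-Markovnikov to a primary alkyl–nickel species, while racemic 9 is turned by halogen-atom abstraction at low-valent nickel into a planar α-amido radical common to both enantiomers; capture of this radical by the chiral alkyl–nickel complex and reductive elimination from trivalent nickel form the C2–C3 bond. The closest known reaction type is the nickel-catalysed enantioconvergent hydroalkylation of unactivated terminal olefins with racemic secondary α-bromo N-alkyl-N-aryl amides, together with the nickel/Pybox enantioconvergent Negishi alkylation of the same N-benzyl-N-phenyl amides. No ring is closed. The new C2 stereocentre is set by the ligand alone (catalyst control), and since C6 is four bonds away and cannot bias it, pairing the (R)-olefin with the right ligand antipode should give the (2R,6S) diastereomer. The step needs three selectivities: hydrometalation of the terminal olefin beside the trisubstituted one (secured by the large rate difference for Ni–H insertion), linear instead of chain-walked coupling (the primary alkyl–nickel is the reactive isomer), and intermolecular capture of the C2 radical instead of cyclisation onto its own olefin (only 4-exo or 5-endo modes exist). The imide, the furan and the C6–H should survive because the medium is only weakly basic and at room temperature.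

Step 8
Reactants: 20 (2R,6S)-N-benzyl-7-[(4S)-4-benzyl-2-oxo-1,3-oxazolidin-3-yl]-6-[3-(furan-3-yl)propyl]-2-(4-methylpent-3-en-1-yl)-7-oxo-N-phenylheptanamide
Product: 22 methyl (2R,6S)-7-[(4S)-4-benzyl-2-oxo-1,3-oxazolidin-3-yl]-6-[3-(furan-3-yl)propyl]-2-(4-methylpent-3-en-1-yl)-7-oxoheptanoate, via O-methyl imidate salt 21 (not isolated)
Conditions: Me3OBF4, 2,6-di-tert-butyl-4-methylpyridine, CH2Cl2, 0 °C to rt; then sat. aq. NaHCO3, 0 °C
Reagents that add atoms: trimethyloxonium tetrafluoroborate, C[O+](C)C.F[B-](F)(F)F; water, O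
Why: The amide oxygen is the most Lewis-basic site of 20 (imide carbonyls, furan and olefin are far less nucleophilic toward the oxonium salt), so O-methylation should give an imidate salt whose hydrolysis expels the weakly basic N-benzylaniline and keeps the O-methyl group as the methyl ester (conversion of a tertiary amide into an ester through its imidate salt), and no base strong enough to deprotonate C2 is present.

Step 9
Reactants: 22 methyl (2R,6S)-7-[(4S)-4-benzyl-2-oxo-1,3-oxazolidin-3-yl]-6-[3-(furan-3-yl)propyl]-2-(4-methylpent-3-en-1-yl)-7-oxoheptanoate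
Product: 24 (2S,6R)-2-[3-(furan-3-yl)propyl]-7-methoxy-6-(4-methylpent-3-en-1-yl)-7-oxoheptanoic acid, via lithium percarboxylate 23 (not isolated)
Conditions: LiOH, H2O2, THF/H2O, 0 °C; then aq. Na2SO3, 0 °C; then 1 M HCl to pH 3
Reagents that add atoms: hydrogen peroxide, OO
Why: Hydroperoxide should attack the exocyclic imide carbonyl far faster than the hindered α-branched methyl ester (standard LiOH/H2O2 cleavage of Evans imides), the percarboxylate is reduced by sulfite before acidification so that no peracid can oxidise the olefin or the furan, and neither stereocentre is enolised at 0 °C.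

**Compound list**

1 | (4-carboxybutyl)triphenylphosphonium bromide | OC(=O)CCCC[P+](c1ccccc1)(c1ccccc1)c1ccccc1.[Br-] | starting material
2 | acetone | CC(C)=O | starting material
3 | potassium 5-(triphenyl-λ5-phosphanylidene)pentanoate (ylide) | [K+].[O-]C(=O)CCCC=P(c1ccccc1)(c1ccccc1)c1ccccc1 | intermediate
4 | 6-methylhept-5-enoic acid | CC(C)=CCCCC(=O)O | intermediate
5 | N-benzylaniline | c1ccc(CNc2ccccc2)cc1 | starting material
6 | 6-methylhept-5-enoyl chloride | CC(C)=CCCCC(Cl)=O | intermediate
7 | N-benzyl-6-methyl-N-phenylhept-5-enamide | CC(C)=CCCCC(=O)N(Cc1ccccc1)c1ccccc1 | intermediate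
8 | lithium enolate of 7 (geometry immaterial) | [Li+].[O-]C(=CCCC=C(C)C)N(Cc1ccccc1)c1ccccc1 | intermediate
9 | rac-N-benzyl-2-bromo-6-methyl-N-phenylhept-5-enamide | CC(C)=CCCC(Br)C(=O)N(Cc1ccccc1)c1ccccc1 | intermediate
10 | (S)-4-benzyloxazolidin-2-one | O=C1N[C@@H](Cc2ccccc2)CO1 | starting material
11 | pent-4-enoyl chloride | C=CCCC(Cl)=O | starting material
12 | lithium (S)-4-benzyl-2-oxooxazolidin-3-ide | [Li+].O=C1[N-][C@@H](Cc2ccccc2)CO1 | intermediate
13 | (S)-4-benzyl-3-(pent-4-enoyl)oxazolidin-2-one | C=CCCC(=O)N1[C@@H](Cc2ccccc2)COC1=O | intermediate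
14 | 3-bromofuran | Brc1ccoc1 | starting material
15 | (S)-4-benzyl-3-[5-(9-borabicyclo[3.3.1]nonan-9-yl)pentanoyl]oxazolidin-2-one | C1CCC2CCCC1B2CCCCC(=O)N1[C@@H](Cc2ccccc2)COC1=O | intermediate
16 | (S)-4-benzyl-3-[5-(furan-3-yl)pentanoyl]oxazolidin-2-one | O=C(CCCCc1ccoc1)N1[C@@H](Cc2ccccc2)COC1=O | intermediate
17 | allyl iodide | C=CCI | starting material
18 | sodium (Z)-1-[(S)-4-benzyl-2-oxooxazolidin-3-yl]-5-(furan-3-yl)pent-1-en-1-olate | [Na+].[O-]/C(=C\CCCc1ccoc1)N1[C@@H](Cc2ccccc2)COC1=O | intermediate
19 | (4S)-4-benzyl-3-[(2R)-5-(furan-3-yl)-2-(prop-2-en-1-yl)pentanoyl]-1,3-oxazolidin-2-one | C=CC[C@@H](CCCc1ccoc1)C(=O)N1[C@@H](Cc2ccccc2)COC1=O | intermediate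
20 | (2R,6S)-N-benzyl-7-[(4S)-4-benzyl-2-oxo-1,3-oxazolidin-3-yl]-6-[3-(furan-3-yl)propyl]-2-(4-methylpent-3-en-1-yl)-7-oxo-N-phenylheptanamide | O=C(N(Cc1ccccc1)c1ccccc1)[C@@H](CCC=C(C)C)CCC[C@@H](CCCc1ccoc1)C(=O)N1[C@@H](Cc2ccccc2)COC1=O | intermediate
21 | O-methyl imidate (N-benzyl-N-phenyl methoxyiminium) tetrafluoroborate of 20 | COC(=[N+](Cc1ccccc1)c1ccccc1)[C@@H](CCC=C(C)C)CCC[C@@H](CCCc1ccoc1)C(=O)N1[C@@H](Cc2ccccc2)COC1=O.F[B-](F)(F)F | intermediate
22 | methyl (2R,6S)-7-[(4S)-4-benzyl-2-oxo-1,3-oxazolidin-3-yl]-6-[3-(furan-3-yl)propyl]-2-(4-methylpent-3-en-1-yl)-7-oxoheptanoate | COC(=O)[C@@H](CCC=C(C)C)CCC[C@@H](CCCc1ccoc1)C(=O)N1[C@@H](Cc2ccccc2)COC1=O | intermediate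
23 | lithium (2S,6R)-2-[3-(furan-3-yl)propyl]-7-methoxy-6-(4-methylpent-3-en-1-yl)-7-oxoheptaneperoxoate | COC(=O)[C@@H](CCC=C(C)C)CCC[C@@H](CCCc1ccoc1)C(=O)O[O-].[Li+] | intermediate
24 | (2S,6R)-2-[3-(furan-3-yl)propyl]-7-methoxy-6-(4-methylpent-3-en-1-yl)-7-oxoheptanoic acid | COC(=O)[C@@H](CCC=C(C)C)CCC[C@@H](CCCc1ccoc1)C(=O)O | target

**Summary**

Total step count: 9. Longest linear sequence: 6 (steps 4, 5, 6, 7, 8, 9; the branch through steps 1, 2, 3 and then 7, 8, 9 is equally long).

Three steps most likely to fail: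

Step 7. What may go wrong: hydrodebromination of 9 by the nickel hydride, migration of the olefin of 19 along the chain toward C6 before coupling, or insufficient enantio-induction with this α-substituent. The fallback sets out from 19 and comes back at 20. It takes the hydrometalation out of the catalytic cycle and uses a preformed organozinc. 19 is hydroborated with 9-BBN-H to the B-alkyl-9-BBN adduct of 19 F1, which is oxidised with trimethylamine N-oxide (no nucleophilic peroxide, so the imide is spared) to (4S)-4-benzyl-3-[(2R)-5-(furan-3-yl)-2-(3-hydroxypropyl)pentanoyl]-1,3-oxazolidin-2-one F2. PPh3/I2/imidazole (Appel reaction) should give (4S)-4-benzyl-3-[(2R)-5-(furan-3-yl)-2-(3-iodopropyl)pentanoyl]-1,3-oxazolidin-2-one F3. Iodine-activated zinc dust in DMA should insert to give {(4R)-4-[(4S)-4-benzyl-2-oxo-1,3-oxazolidine-3-carbonyl]-7-(furan-3-yl)heptyl}zinc iodide F4. F4 is cross-coupled with racemic 9 under NiCl2·glyme/(i-Pr)-Pybox in DMI/THF at 0 °C (enantioconvergent Negishi alkylation of α-bromo N-benzyl-N-phenyl amides) to give 20.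

Step 8. What may go wrong: slow O-methylation of the hindered anilide, methylation or acid-induced decomposition of the furan, or loss of configuration at C2 by deprotonation of the imidate salt. The fallback sets out from 20 and comes back at 24. It removes the anilide reductively. 20 is first cleaved with LiOH/H2O2 and a sulfite quench as in step 9, through lithium (2S,6R)-7-[benzyl(phenyl)amino]-2-[3-(furan-3-yl)propyl]-6-(4-methylpent-3-en-1-yl)-7-oxoheptaneperoxoate F5, to (2S,6R)-7-[benzyl(phenyl)amino]-2-[3-(furan-3-yl)propyl]-6-(4-methylpent-3-en-1-yl)-7-oxoheptanoic acid F6. Excess LiBHEt3 in THF at 0 °C should reduce the tertiary anilide of the lithium carboxylate, the carboxylate itself being inert, to (2S,6R)-2-[3-(furan-3-yl)propyl]-6-(hydroxymethyl)-10-methylundec-9-enoic acid F7. KHCO3/allyl bromide in DMF should esterify the carboxylate only, giving prop-2-en-1-yl (2S,6R)-2-[3-(furan-3-yl)propyl]-6-(hydroxymethyl)-10-methylundec-9-enoate F8. Dess–Martin periodinane should give prop-2-en-1-yl (2S,6R)-6-formyl-2-[3-(furan-3-yl)propyl]-10-methylundec-9-enoate F9, and buffered NaClO2 with 2-methyl-2-butene (Pinnick oxidation) should give (2R,6S)-6-[3-(furan-3-yl)propyl]-2-(4-methylpent-3-en-1-yl)-7-oxo-7-(prop-2-en-1-yloxy)heptanoic acid F10. Me3SiCHN2 in toluene/MeOH should give 7-methyl 1-prop-2-en-1-yl (2S,6R)-2-[3-(furan-3-yl)propyl]-6-(4-methylpent-3-en-1-yl)heptanedioate F11. Pd(PPh3)4 (zerovalent palladium) with morpholine then removes the allyl group to give 24.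

Step 9. What may go wrong: competing saponification or perhydrolysis of the C1 methyl ester, or oxidation of the olefin or the furan by the peracid if the reductive quench is incomplete. The fallback sets out from 22 and comes back at 24. It is a non-oxidative two-stage cleavage. LiSEt (from EtSH and n-BuLi, THF, 0 °C) should convert the imide into methyl (2R,6S)-7-(ethylsulfanyl)-6-[3-(furan-3-yl)propyl]-2-(4-methylpent-3-en-1-yl)-7-oxoheptanoate F12 and leave the methyl ester untouched. Silver-assisted hydrolysis (AgNO3, 2,6-lutidine, THF/H2O) should then give 24.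

**Further compounds**

F1 | step 7 | B-alkyl-9-BBN adduct of 19, (4S)-4-benzyl-3-{2-[3-(9-borabicyclo[3.3.1]nonan-9-yl)propyl]-5-(furan-3-yl)pentanoyl}-1,3-oxazolidin-2-one, α-carbon arranged as in 19 | C1CCC2CCCC1B2CCC[C@@H](CCCc1ccoc1)C(=O)N1[C@@H](Cc2ccccc2)COC1=O
F2 | step 7 | (4S)-4-benzyl-3-[(2R)-5-(furan-3-yl)-2-(3-hydroxypropyl)pentanoyl]-1,3-oxazolidin-2-one | OCCC[C@@H](CCCc1ccoc1)C(=O)N1[C@@H](Cc2ccccc2)COC1=O
F3 | step 7 | (4S)-4-benzyl-3-[(2R)-5-(furan-3-yl)-2-(3-iodopropyl)pentanoyl]-1,3-oxazolidin-2-one | ICCC[C@@H](CCCc1ccoc1)C(=O)N1[C@@H](Cc2ccccc2)COC1=O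
F4 | step 7 | {(4R)-4-[(4S)-4-benzyl-2-oxo-1,3-oxazolidine-3-carbonyl]-7-(furan-3-yl)heptyl}zinc iodide | I[Zn]CCC[C@@H](CCCc1ccoc1)C(=O)N1[C@@H](Cc2ccccc2)COC1=O
F5 | step 8 | lithium (2S,6R)-7-[benzyl(phenyl)amino]-2-[3-(furan-3-yl)propyl]-6-(4-methylpent-3-en-1-yl)-7-oxoheptaneperoxoate | O=C(N(Cc1ccccc1)c1ccccc1)[C@@H](CCC=C(C)C)CCC[C@@H](CCCc1ccoc1)C(=O)O[O-].[Li+]
F6 | step 8 | (2S,6R)-7-[benzyl(phenyl)amino]-2-[3-(furan-3-yl)propyl]-6-(4-methylpent-3-en-1-yl)-7-oxoheptanoic acid | O=C(N(Cc1ccccc1)c1ccccc1)[C@@H](CCC=C(C)C)CCC[C@@H](CCCc1ccoc1)C(=O)O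
F7 | step 8 | (2S,6R)-2-[3-(furan-3-yl)propyl]-6-(hydroxymethyl)-10-methylundec-9-enoic acid | OC[C@@H](CCC=C(C)C)CCC[C@@H](CCCc1ccoc1)C(=O)O
F8 | step 8 | prop-2-en-1-yl (2S,6R)-2-[3-(furan-3-yl)propyl]-6-(hydroxymethyl)-10-methylundec-9-enoate | OC[C@@H](CCC=C(C)C)CCC[C@@H](CCCc1ccoc1)C(=O)OCC=C
F9 | step 8 | prop-2-en-1-yl (2S,6R)-6-formyl-2-[3-(furan-3-yl)propyl]-10-methylundec-9-enoate | O=C[C@@H](CCC=C(C)C)CCC[C@@H](CCCc1ccoc1)C(=O)OCC=C
F10 | step 8 | (2R,6S)-6-[3-(furan-3-yl)propyl]-2-(4-methylpent-3-en-1-yl)-7-oxo-7-(prop-2-en-1-yloxy)heptanoic acid | OC(=O)[C@@H](CCC=C(C)C)CCC[C@@H](CCCc1ccoc1)C(=O)OCC=C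
F11 | step 8 | 7-methyl 1-prop-2-en-1-yl (2S,6R)-2-[3-(furan-3-yl)propyl]-6-(4-methylpent-3-en-1-yl)heptanedioate | COC(=O)[C@@H](CCC=C(C)C)CCC[C@@H](CCCc1ccoc1)C(=O)OCC=C
F12 | step 9 | methyl (2R,6S)-7-(ethylsulfanyl)-6-[3-(furan-3-yl)propyl]-2-(4-methylpent-3-en-1-yl)-7-oxoheptanoate | COC(=O)[C@@H](CCC=C(C)C)CCC[C@@H](CCCc1ccoc1)C(=O)SCC
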